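**Plan**
1. Retrosynthetic cuts, in order: the three phenolic O–CH2OMe bonds, then C2–C1' (ring B off a chromone), then O1–C2 and C4–C4a (ring C off a ring A aryl bromide), then C8''=CH2 and C8''–CH3 of the isopropenyl group, and last C1''–C2''. Lavandulyl numbering: C1'' is the benzylic CH2, C2'' the methine, C8'' the isopropenyl carbon on C2''.
2. Feature that allows the last cut: C1'' is a benzylic CH2 on C6 of ring A, ortho to the phenolic oxygens on C5 and C7. C2'' is alpha to C8'', which can be carried as an aldehyde carbon, so C1''–C2'' is the alpha-alkylation of 5-methylhex-4-enal by a ring A o-quinone methide.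
3. Forward order: ring A is bought. A temporary 2-chromanol ring (O5–C8''–C2''–C1'') closes in the key step and is reopened by MeMgBr. C8'' then becomes the isopropenyl group, ring C closes as a chromone, and ring B is attached last.
4. Regiochemistry: only the oxygen para to the side chain carries a silyl group, and a bromine sits next to it (installed before any alkene is present). Acylation and ring closure can therefore lead only to the 6-lavandulyl isomer.
5. Stereochemistry: C2'' (S) comes from the open enamine face of an (R)-diarylprolinol silyl ether catalyst. C2 (S) comes from a chiral diphosphine on rhodium in the conjugate arylation.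

Key step: step 5

Remark 1: CIP analysis of the target structure gives 2S and 2''S (at C2'': isopropenyl > benzylic CH2 > prenyl CH2 > H).
Remark 2 (assumption): the bromination in step 3 is taken to occur ortho to the chelated hydroxyl. The other regioisomer would merge into the same compound once both oxygens flanking the side chain carry MOM groups (step 7), so the route does not depend on this.

Step 1
Reactants: 1 2,4,6-trihydroxybenzaldehyde
Product: 2 2,6-dihydroxy-4-(triisopropylsilyloxy)benzaldehyde
Conditions: TIPSCl (1.05 equiv), imidazole, DMF, 0 °C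
Reagents that add atoms: triisopropylsilyl chloride, CC(C)[Si](Cl)(C(C)C)C(C)C
Why: Chemoselective O-silylation: the two ortho hydroxyls are tied up in hydrogen bonds to the formyl group, so the more acidic, unchelated 4-OH should react first, and this silyl ether marks the oxygen that later becomes O1.

Step 2
Reactants: 2 2,6-dihydroxy-4-(triisopropylsilyloxy)benzaldehyde
Product: 3 2-hydroxy-6-(methoxymethoxy)-4-(triisopropylsilyloxy)benzaldehyde
Conditions: MOMCl (1.1 equiv), iPr2NEt, CH2Cl2, 0 °C
Reagents that add atoms: chloromethyl methyl ether, COCCl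
Why: O-Alkylation (MOM acetal formation) of one of two equivalent phenols; once one is capped, the other sits in a strong chelate to the aldehyde and should resist a second alkylation with a tertiary amine base.

Step 3
Reactants: 3 2-hydroxy-6-(methoxymethoxy)-4-(triisopropylsilyloxy)benzaldehyde
Product: 4 3-bromo-2-hydroxy-6-(methoxymethoxy)-4-(triisopropylsilyloxy)benzaldehyde
Conditions: NBS (1.0 equiv), CH2Cl2, −20 °C to 0 °C
Reagents that add atoms: N-bromosuccinimide, O=C1CCC(=O)N1Br
Why: Electrophilic aromatic bromination of a trioxygenated ring, done before any alkene is present and expected ortho to the free phenol at the less crowded open position; the bromine is the handle for the later C4–C4a bond.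

Step 4
Reactants: 4 3-bromo-2-hydroxy-6-(methoxymethoxy)-4-(triisopropylsilyloxy)benzaldehyde
Product: 5 2-bromo-6-(hydroxymethyl)-5-(methoxymethoxy)-3-(triisopropylsilyloxy)phenol
Conditions: NaBH4, THF–MeOH, 0 °C; pH 7 buffer work-up, used crude
Reagents that add atoms: none
Why: Borohydride reduction of an aldehyde; low temperature and a neutral work-up are chosen because the trioxygenated benzylic alcohol ionises easily, and the crude product goes straight into step 5.

Step 5
Reactants: 5 2-bromo-6-(hydroxymethyl)-5-(methoxymethoxy)-3-(triisopropylsilyloxy)phenol; 6 5-methylhex-4-enal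
Product: 10 (3S)-8-bromo-5-(methoxymethoxy)-3-(3-methylbut-2-enyl)-7-(triisopropylsilyloxy)chroman-2-ol (anomer mixture), via o-quinone methide 7 (not isolated), via enamine 8 (not isolated), via hydroxy aldehyde 9 (not isolated)
Conditions: (R)-2-[diphenyl(trimethylsilyloxy)methyl]pyrrolidine (20 mol %), 4-O2NC6H4CO2H (20 mol %), 6 (3 equiv), CH2Cl2, 0 °C to rt, slow addition of 5
Reagents that add atoms: none
Why: The carboxylic acid dehydrates the electron-rich salicyl alcohol 5 to o-quinone methide 7, the E-enamine 8 attacks its unsubstituted CH2 terminus with rearomatisation of ring A (forming C1''–C2''), and the water just released hydrolyses the iminium ion to hydroxy aldehyde 9 and frees the amine. The closest known reaction type is the amine-catalysed formal [4+2] annulation (Michael addition then hemiacetalisation) of enolisable aldehydes with o-quinone methides generated in situ, which gives 2-chromanols. The temporary pyran ring closes by reversible 6-exo-trig addition of the phenolic oxygen (the later O5) to the aldehyde carbon, and the anomeric centre is left as a mixture because it is destroyed in step 6. The only lasting stereocentre, C3 of 10 (the later C2''), is controlled by the catalyst alone: the methide carbon carries two hydrogens, so only the enamine face matters, and the CPh2(OSiMe3) group of the (R)-pyrrolidine screens one face of the s-trans E-enamine, which by the sense established for carbon electrophiles with this catalyst family should give 3S. The step needs capture of 7 by 8 ahead of alkylation of the electron-rich precursor by 7 and ahead of lasting N-alkylation of the catalyst; slow addition of 5 to an excess of 6, the stabilisation of 7 by its ortho-alkoxy and para-silyloxy donors, the bromine that deactivates and blocks the ring, and the crowded catalyst nitrogen all work in that direction. Ring closure to 10 masks the aldehyde, and the alpha-branched open form re-forms an enamine only reluctantly, so the new centre should not epimerise.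

Step 6
Reactants: 10 (3S)-8-bromo-5-(methoxymethoxy)-3-(3-methylbut-2-enyl)-7-(triisopropylsilyloxy)chroman-2-ol
Product: 11 2-bromo-6-[(2S)-2-(1-hydroxyethyl)-5-methylhex-4-enyl]-5-(methoxymethoxy)-3-(triisopropylsilyloxy)phenol (carbinol epimers)
Conditions: MeMgBr (3.5 equiv), THF, −40 °C to 0 °C; aqueous quench
Reagents that add atoms: methylmagnesium bromide, C[Mg]Br
Why: Grignard addition to a lactol through its open hydroxy-aldehyde form (one equivalent deprotonates, the next adds), which opens the temporary ring; addition to the aldehyde is much faster than enolisation, so C2'' is kept, and the new carbinol centre is erased in step 8.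

Step 7
Reactants: 11 2-bromo-6-[(2S)-2-(1-hydroxyethyl)-5-methylhex-4-enyl]-5-(methoxymethoxy)-3-(triisopropylsilyloxy)phenol
Product: 12 (3S)-3-[[3-bromo-2,6-bis(methoxymethoxy)-4-(triisopropylsilyloxy)phenyl]methyl]-6-methylhept-5-en-2-ol (carbinol epimers)
Conditions: MOMCl (1.3 equiv), K2CO3, acetone, rt
Reagents that add atoms: chloromethyl methyl ether, COCCl
Why: Williamson-type phenol protection: K2CO3 deprotonates only the acidic ortho-bromophenol, so the secondary alcohol stays free, and ring A now carries identical MOM ethers on both sides of the side chain.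

Step 8
Reactants: 12 (3S)-3-[[3-bromo-2,6-bis(methoxymethoxy)-4-(triisopropylsilyloxy)phenyl]methyl]-6-methylhept-5-en-2-ol
Product: 13 (3S)-3-[[3-bromo-2,6-bis(methoxymethoxy)-4-(triisopropylsilyloxy)phenyl]methyl]-6-methylhept-5-en-2-one
Conditions: Dess–Martin periodinane, CH2Cl2, 0 °C to rt
Reagents that add atoms: none
Why: Dess–Martin oxidation, a near-neutral alcohol oxidation that tolerates MOM ethers, the silyl ether, the aryl bromide and the trisubstituted alkene and does not enolise the alpha-branched ketone.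

Step 9
Reactants: 13 (3S)-3-[[3-bromo-2,6-bis(methoxymethoxy)-4-(triisopropylsilyloxy)phenyl]methyl]-6-methylhept-5-en-2-one
Product: 14 [2-bromo-3,5-bis(methoxymethoxy)-4-[(2S)-5-methyl-2-(prop-1-en-2-yl)hex-4-enyl]phenoxy]triisopropylsilane
Conditions: Cp2TiMe2 (2.5 equiv), toluene, 70 °C, dark
Reagents that add atoms: dimethyltitanocene Cp2TiMe2, C[Ti](C)(C1C=CC=C1)C1C=CC=C1
Why: Petasis methylenation: the non-basic titanium methylidene converts the ketone through an oxatitanacyclobutane, avoiding the enolisation and loss of C2'' configuration that a basic Wittig ylide could cause.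

Step 10
Reactants: 15 (trimethylsilyl)acetylene
Product: 17 N-methoxy-N-methyl-3-(trimethylsilyl)prop-2-ynamide, via lithium acetylide 16 (not isolated)
Conditions: n-BuLi, THF, −78 °C; ClC(O)N(OMe)Me, −78 °C to rt
Reagents that add atoms: N-methoxy-N-methylcarbamoyl chloride, CON(C)C(=O)Cl
Why: Acylation of a lithium acetylide with a carbamoyl chloride, a standard entry to alkynyl Weinreb amides.

Step 11
Reactants: 14 [2-bromo-3,5-bis(methoxymethoxy)-4-[(2S)-5-methyl-2-(prop-1-en-2-yl)hex-4-enyl]phenoxy]triisopropylsilane; 17 N-methoxy-N-methyl-3-(trimethylsilyl)prop-2-ynamide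
Product: 19 1-[2,4-bis(methoxymethoxy)-3-[(2S)-5-methyl-2-(prop-1-en-2-yl)hex-4-enyl]-6-(triisopropylsilyloxy)phenyl]-3-(trimethylsilyl)prop-2-yn-1-one, via aryllithium 18 (not isolated)
Conditions: n-BuLi (1.05 equiv), THF, −78 °C, 10 min; 17 (1.5 equiv), −78 °C to −40 °C; cold aqueous quench (pH 7 buffer)
Reagents that add atoms: none
Why: Bromine–lithium exchange followed by Weinreb ketone synthesis: exchange at −78 °C is faster than allylic deprotonation or O-to-C migration of the bulky silyl group, the MOM oxygen chelates the aryllithium, and the non-enolisable amide forms a stable chelate that stops at the ketone.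

Step 12
Reactants: 19 1-[2,4-bis(methoxymethoxy)-3-[(2S)-5-methyl-2-(prop-1-en-2-yl)hex-4-enyl]-6-(triisopropylsilyloxy)phenyl]-3-(trimethylsilyl)prop-2-yn-1-one
Product: 21 5,7-bis(methoxymethoxy)-6-[(2S)-5-methyl-2-(prop-1-en-2-yl)hex-4-enyl]-4H-chromen-4-one, via hydroxy ynone 20 (not isolated)
Conditions: Bu4NF (2.2 equiv, 1 M in THF, water-containing), THF, −20 °C to 0 °C
Reagents that add atoms: none
Why: Fluoride removes both silyl groups and the liberated phenoxide adds to the terminal ynone in a 6-endo-dig oxa-Michael closure (the known chromone synthesis from o-silyloxyaryl ynones); only the oxygen para to the side chain is free, which fixes the 6-lavandulyl pattern without any acid.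

Step 13
Reactants: 22 4-bromo-3-methoxyphenol
Product: 23 1-bromo-2-methoxy-4-(methoxymethoxy)benzene
Conditions: MOMCl, iPr2NEt, CH2Cl2, 0 °C to rt
Reagents that add atoms: chloromethyl methyl ether, COCCl
Why: Standard MOM protection of a phenol, chosen so that all phenol protecting groups fall in one final operation.

Step 14
Reactants: 23 1-bromo-2-methoxy-4-(methoxymethoxy)benzene
Product: 26 [2-methoxy-4-(methoxymethoxy)phenyl]boronic acid, via aryllithium 24 (not isolated), via lithium triisopropoxyborate 25 (not isolated)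
Conditions: B(OiPr)3 (1.3 equiv), n-BuLi (1.1 equiv, added last), THF–toluene, −78 °C to rt; aqueous work-up
Reagents that add atoms: triisopropyl borate, CC(C)OB(OC(C)C)OC(C)C; water, O
Why: Bromine–lithium exchange with in situ borate trapping and hydrolysis, the usual route to arylboronic acids; the MOM ether survives the nearly neutral work-up.

Step 15
Reactants: 21 5,7-bis(methoxymethoxy)-6-[(2S)-5-methyl-2-(prop-1-en-2-yl)hex-4-enyl]-4H-chromen-4-one; 26 [2-methoxy-4-(methoxymethoxy)phenyl]boronic acid
Product: 27 (2S)-2-[2-methoxy-4-(methoxymethoxy)phenyl]-5,7-bis(methoxymethoxy)-6-[(2S)-5-methyl-2-(prop-1-en-2-yl)hex-4-enyl]chroman-4-one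
Conditions: [Rh(OH)(cod)]2 (2.5 mol %), (S)-2,2'-bis[bis(3,4,5-trifluorophenyl)phosphino]-6,6'-dimethoxybiphenyl (5.5 mol %), 26 (3 equiv), toluene–H2O, 25–40 °C
Reagents that add atoms: none
Why: Hayashi–Miyaura reaction (rhodium-catalysed asymmetric 1,4-addition of an arylboronic acid), known for chromones including 5,7-dioxygenated ones: the aryl–rhodium species inserts C2=C3 on the face left open by the (S)-biaryl diphosphine, which by the quadrant model for cyclic enones should give 2S regardless of the remote C2'' centre, fast protonation of the rhodium enolate by water counters ring opening to the chalcone, and the isolated alkenes are inert.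

Step 16
Reactants: 27 (2S)-2-[2-methoxy-4-(methoxymethoxy)phenyl]-5,7-bis(methoxymethoxy)-6-[(2S)-5-methyl-2-(prop-1-en-2-yl)hex-4-enyl]chroman-4-one
Product: 28 (2S)-5,7-dihydroxy-2-(4-hydroxy-2-methoxyphenyl)-6-[(2S)-5-methyl-2-(prop-1-en-2-yl)hex-4-enyl]chroman-4-one (CNP0102823.1)
Conditions: HCl (1.25 M in MeOH), MeOH–THF, 0 °C to rt
Reagents that add atoms: none
Why: Acid-catalysed acetal exchange with methanol (MOM cleavage), widely used on prenylated flavanones; dilute acid at or below room temperature is chosen so that the isopropenyl group is not protonated (chroman formation with O5 or O7) and the C2–O1 bond does not ionise (epimerisation).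

**Compound list**
1 | 2,4,6-trihydroxybenzaldehyde | O=Cc1c(O)cc(O)cc1O | starting material
2 | 2,6-dihydroxy-4-(triisopropylsilyloxy)benzaldehyde | O=Cc1c(O)cc(O[Si](C(C)C)(C(C)C)C(C)C)cc1O | intermediate
3 | 2-hydroxy-6-(methoxymethoxy)-4-(triisopropylsilyloxy)benzaldehyde | O=Cc1c(O)cc(O[Si](C(C)C)(C(C)C)C(C)C)cc1OCOC | intermediate
4 | 3-bromo-2-hydroxy-6-(methoxymethoxy)-4-(triisopropylsilyloxy)benzaldehyde | O=Cc1c(O)c(Br)c(O[Si](C(C)C)(C(C)C)C(C)C)cc1OCOC | intermediate
5 | 2-bromo-6-(hydroxymethyl)-5-(methoxymethoxy)-3-(triisopropylsilyloxy)phenol | OCc1c(O)c(Br)c(O[Si](C(C)C)(C(C)C)C(C)C)cc1OCOC | intermediate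
6 | 5-methylhex-4-enal | CC(C)=CCCC=O | starting material
7 | 2-bromo-5-(methoxymethoxy)-6-methylidene-3-(triisopropylsilyloxy)cyclohexa-2,4-dien-1-one (o-quinone methide) | C=C1C(=O)C(Br)=C(O[Si](C(C)C)(C(C)C)C(C)C)C=C1OCOC | intermediate
8 | (E)-enamine of 6 and (R)-2-[diphenyl(trimethylsilyloxy)methyl]pyrrolidine | C[Si](C)(C)OC(c1ccccc1)(c1ccccc1)[C@H]1CCCN1/C=C/CC=C(C)C | intermediate
9 | (2S)-2-[[3-bromo-2-hydroxy-6-(methoxymethoxy)-4-(triisopropylsilyloxy)phenyl]methyl]-5-methylhex-4-enal | O=C[C@@H](CC=C(C)C)Cc1c(O)c(Br)c(O[Si](C(C)C)(C(C)C)C(C)C)cc1OCOC | intermediate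
10 | (3S)-8-bromo-5-(methoxymethoxy)-3-(3-methylbut-2-enyl)-7-(triisopropylsilyloxy)chroman-2-ol, anomer mixture | OC1[C@@H](CC=C(C)C)Cc2c(OCOC)cc(O[Si](C(C)C)(C(C)C)C(C)C)c(Br)c2O1 | intermediate
11 | 2-bromo-6-[(2S)-2-(1-hydroxyethyl)-5-methylhex-4-enyl]-5-(methoxymethoxy)-3-(triisopropylsilyloxy)phenol, carbinol epimers | CC(O)[C@@H](CC=C(C)C)Cc1c(O)c(Br)c(O[Si](C(C)C)(C(C)C)C(C)C)cc1OCOC | intermediate
12 | (3S)-3-[[3-bromo-2,6-bis(methoxymethoxy)-4-(triisopropylsilyloxy)phenyl]methyl]-6-methylhept-5-en-2-ol, carbinol epimers | CC(O)[C@@H](CC=C(C)C)Cc1c(OCOC)c(Br)c(O[Si](C(C)C)(C(C)C)C(C)C)cc1OCOC | intermediate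
13 | (3S)-3-[[3-bromo-2,6-bis(methoxymethoxy)-4-(triisopropylsilyloxy)phenyl]methyl]-6-methylhept-5-en-2-one | CC(=O)[C@@H](CC=C(C)C)Cc1c(OCOC)c(Br)c(O[Si](C(C)C)(C(C)C)C(C)C)cc1OCOC | intermediate
14 | [2-bromo-3,5-bis(methoxymethoxy)-4-[(2S)-5-methyl-2-(prop-1-en-2-yl)hex-4-enyl]phenoxy]triisopropylsilane | C=C(C)[C@@H](CC=C(C)C)Cc1c(OCOC)c(Br)c(O[Si](C(C)C)(C(C)C)C(C)C)cc1OCOC | intermediate
15 | (trimethylsilyl)acetylene | C#C[Si](C)(C)C | starting material
16 | lithium (trimethylsilyl)acetylide | [Li]C#C[Si](C)(C)C | intermediate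
17 | N-methoxy-N-methyl-3-(trimethylsilyl)prop-2-ynamide | CON(C)C(=O)C#C[Si](C)(C)C | intermediate
18 | aryllithium from 14 (Li in place of Br) | C=C(C)[C@@H](CC=C(C)C)Cc1c(OCOC)c([Li])c(O[Si](C(C)C)(C(C)C)C(C)C)cc1OCOC | intermediate
19 | 1-[2,4-bis(methoxymethoxy)-3-[(2S)-5-methyl-2-(prop-1-en-2-yl)hex-4-enyl]-6-(triisopropylsilyloxy)phenyl]-3-(trimethylsilyl)prop-2-yn-1-one | C=C(C)[C@@H](CC=C(C)C)Cc1c(OCOC)c(C(=O)C#C[Si](C)(C)C)c(O[Si](C(C)C)(C(C)C)C(C)C)cc1OCOC | intermediate
20 | 1-[6-hydroxy-2,4-bis(methoxymethoxy)-3-[(2S)-5-methyl-2-(prop-1-en-2-yl)hex-4-enyl]phenyl]prop-2-yn-1-one | C=C(C)[C@@H](CC=C(C)C)Cc1c(OCOC)c(C(=O)C#C)c(O)cc1OCOC | intermediate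
21 | 5,7-bis(methoxymethoxy)-6-[(2S)-5-methyl-2-(prop-1-en-2-yl)hex-4-enyl]-4H-chromen-4-one | C=C(C)[C@@H](CC=C(C)C)Cc1c(OCOC)cc2occc(=O)c2c1OCOC | intermediate
22 | 4-bromo-3-methoxyphenol | COc1cc(O)ccc1Br | starting material
23 | 1-bromo-2-methoxy-4-(methoxymethoxy)benzene | COCOc1ccc(Br)c(OC)c1 | intermediate
24 | [2-methoxy-4-(methoxymethoxy)phenyl]lithium | COCOc1ccc([Li])c(OC)c1 | intermediate
25 | lithium [2-methoxy-4-(methoxymethoxy)phenyl]triisopropoxyborate | [Li+].COCOc1ccc([B-](OC(C)C)(OC(C)C)OC(C)C)c(OC)c1 | intermediate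
26 | [2-methoxy-4-(methoxymethoxy)phenyl]boronic acid | COCOc1ccc(B(O)O)c(OC)c1 | intermediate
27 | (2S)-2-[2-methoxy-4-(methoxymethoxy)phenyl]-5,7-bis(methoxymethoxy)-6-[(2S)-5-methyl-2-(prop-1-en-2-yl)hex-4-enyl]chroman-4-one | C=C(C)[C@@H](CC=C(C)C)Cc1c(OCOC)cc2c(c1OCOC)C(=O)C[C@@H](c1ccc(OCOC)cc1OC)O2 | intermediate
28 | (2S)-5,7-dihydroxy-2-(4-hydroxy-2-methoxyphenyl)-6-[(2S)-5-methyl-2-(prop-1-en-2-yl)hex-4-enyl]chroman-4-one | C=C(C)[C@@H](CC=C(C)C)Cc1c(O)cc2c(c1O)C(=O)C[C@@H](c1ccc(O)cc1OC)O2 | target

**Step count**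
Total step count: 16.
Longest linear sequence: 13 steps (steps 1–9, 11, 12, 15, 16) from 2,4,6-trihydroxybenzaldehyde.

**Steps most likely to fail**

Step 5.
- What may go wrong: the methide may alkylate its own electron-rich aromatic precursor, it may be held back by the catalyst nitrogen, or the enamine face may be shielded incompletely.
- Fallback: it sets out from 5 and comes back at 10. It moves the nucleophile to the carboxylic acid oxidation level under carbene catalysis.
- Compound 5 is treated with p-toluenesulfinic acid in CH2Cl2 to give the storable sulfone 2-bromo-5-(methoxymethoxy)-6-[(4-methylphenyl)sulfonylmethyl]-3-(triisopropylsilyloxy)phenol F1, which releases 7 only gradually with Cs2CO3.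
- Commercial 5-methylhex-4-enoic acid is activated with carbonyldiimidazole as 1-(1H-imidazol-1-yl)-5-methylhex-4-en-1-one F2.
- A chiral aminoindanol-derived triazolium salt (enantiomer chosen for 3S) converts F2 into an azolium enolate. This enolate undergoes the known carbene-catalysed formal [4+2] annulation with the CH2-terminated methide and should give (3S)-8-bromo-5-(methoxymethoxy)-3-(3-methylbut-2-enyl)-7-(triisopropylsilyloxy)chroman-2-one F3.
- Reduction of F3 with iBu2AlH in CH2Cl2 at −78 °C gives 10.

Step 15.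
- What may go wrong: insertion into the electron-rich, 5-substituted chromone may be slower than protodeboronation of the ortho-substituted, electron-rich boronic acid, and ring opening of the rhodium enolate may erode the C2 configuration.
- Fallback: it sets out from 14 (ring B partner from 23) and comes back at 27. Ring C is built from a chalcone instead.
- Compound 14 is lithiated as in step 11 and acylated with N-methoxy-N-methylacetamide to give 1-[2,4-bis(methoxymethoxy)-3-[(2S)-5-methyl-2-(prop-1-en-2-yl)hex-4-enyl]-6-(triisopropylsilyloxy)phenyl]ethanone F4.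
- Bu4NF then frees 1-[6-hydroxy-2,4-bis(methoxymethoxy)-3-[(2S)-5-methyl-2-(prop-1-en-2-yl)hex-4-enyl]phenyl]ethanone F5.
- Compound 23 is lithiated and formylated with DMF to give 2-methoxy-4-(methoxymethoxy)benzaldehyde F6.
- Claisen–Schmidt condensation of F5 with F6 (KOH, EtOH) gives (E)-1-[6-hydroxy-2,4-bis(methoxymethoxy)-3-[(2S)-5-methyl-2-(prop-1-en-2-yl)hex-4-enyl]phenyl]-3-[2-methoxy-4-(methoxymethoxy)phenyl]prop-2-en-1-one F7.
- Intramolecular oxa-Michael cyclisation of F7 with a cinchona-derived thiourea (pseudoenantiomer chosen for 2S) closes ring C to 27.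
- Because C2'' is fixed, the C2 epimer is a diastereomer. It can be removed by HPLC and recycled through base-induced ring opening back to F7.

Step 12.
- What may go wrong: the unmasked terminal ynone may oligomerise by intermolecular conjugate addition, or 5-exo-dig closure may compete with the 6-endo-dig mode.
- Fallback: it sets out from 19 and comes back at 21. The ynone is tamed before the phenol is released.
- Stirring 19 with Et2NH in MeOH removes the alkynyl silyl group and adds the amine, giving the stable (E)-1-[2,4-bis(methoxymethoxy)-3-[(2S)-5-methyl-2-(prop-1-en-2-yl)hex-4-enyl]-6-(triisopropylsilyloxy)phenyl]-3-(diethylamino)prop-2-en-1-one F8.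
- Bu4NF buffered with AcOH then frees the phenol, which closes ring C by 6-endo-trig addition–elimination with loss of the amine. This is the enaminone route to chromones and leaves no 5-exo alternative.

**Further compounds**
F1 | step 5 | 2-bromo-5-(methoxymethoxy)-6-[(4-methylphenyl)sulfonylmethyl]-3-(triisopropylsilyloxy)phenol | Cc1ccc(cc1)S(=O)(=O)Cc1c(O)c(Br)c(O[Si](C(C)C)(C(C)C)C(C)C)cc1OCOC
F2 | step 5 | 1-(1H-imidazol-1-yl)-5-methylhex-4-en-1-one | CC(C)=CCCC(=O)n1ccnc1
F3 | step 5 | (3S)-8-bromo-5-(methoxymethoxy)-3-(3-methylbut-2-enyl)-7-(triisopropylsilyloxy)chroman-2-one | O=C1[C@@H](CC=C(C)C)Cc2c(OCOC)cc(O[Si](C(C)C)(C(C)C)C(C)C)c(Br)c2O1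
F4 | step 15 | 1-[2,4-bis(methoxymethoxy)-3-[(2S)-5-methyl-2-(prop-1-en-2-yl)hex-4-enyl]-6-(triisopropylsilyloxy)phenyl]ethanone | C=C(C)[C@@H](CC=C(C)C)Cc1c(OCOC)c(C(C)=O)c(O[Si](C(C)C)(C(C)C)C(C)C)cc1OCOC
F5 | step 15 | 1-[6-hydroxy-2,4-bis(methoxymethoxy)-3-[(2S)-5-methyl-2-(prop-1-en-2-yl)hex-4-enyl]phenyl]ethanone | C=C(C)[C@@H](CC=C(C)C)Cc1c(OCOC)c(C(C)=O)c(O)cc1OCOC
F6 | step 15 | 2-methoxy-4-(methoxymethoxy)benzaldehyde | COCOc1ccc(C=O)c(OC)c1
F7 | step 15 | (E)-1-[6-hydroxy-2,4-bis(methoxymethoxy)-3-[(2S)-5-methyl-2-(prop-1-en-2-yl)hex-4-enyl]phenyl]-3-[2-methoxy-4-(methoxymethoxy)phenyl]prop-2-en-1-one | C=C(C)[C@@H](CC=C(C)C)Cc1c(OCOC)c(C(=O)/C=C/c2ccc(OCOC)cc2OC)c(O)cc1OCOC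
F8 | step 12 | (E)-1-[2,4-bis(methoxymethoxy)-3-[(2S)-5-methyl-2-(prop-1-en-2-yl)hex-4-enyl]-6-(triisopropylsilyloxy)phenyl]-3-(diethylamino)prop-2-en-1-one | C=C(C)[C@@H](CC=C(C)C)Cc1c(OCOC)c(C(=O)/C=C/N(CC)CC)c(O[Si](C(C)C)(C(C)C)C(C)C)cc1OCOC
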